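**Retrosynthetic overview**
- The target comes from a tetra-allyl precursor by one palladium-mediated deallylation. Its ring carboxyl comes from oxidation of a CH2OH group that is carried as a TIPS ether through all basic steps.
- The cinnamate C–O bond is cut to a benzodioxane cinnamic acid (Knoevenagel–Doebner on an aryl aldehyde, itself from a nitrile) and an allyl (R)-aryl-lactate (aryl Grignard + methyl (R)-glycidate).
- Only one ring is built, the 1,4-dioxane ring; all benzene rings are bought. It is closed late by intramolecular SNAr of a benzylic alkoxide onto an ortho-fluoro, para-cyano aryl ether, with retention at both centres, so the cis ring needs the anti (1S,2R) aryloxy alcohol.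
- The anti alcohol comes from Mitsunobu inversion of the syn alcohol, which comes from an Evans syn aldol between the boron enolate of an N-(aryloxyacetyl)oxazolidinone and 3,4-bis(allyloxy)benzaldehyde. This is the key C–C bond (C2–C3 of the dioxane) and the source of both ring stereocentres.
- The imide comes from 4-fluoro-3-hydroxybenzonitrile and a bromoacetyl oxazolidinone.

Assumption: the SMILES is read literally, so the benzodioxane is 2,3-cis (2S,3S) and the lactate centre is R; "allyl" means prop-2-en-1-yl.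

**Route**

Step 1
Reactants: 1 (4S)-4-benzyl-1,3-oxazolidin-2-one; 2 bromoacetyl bromide
Product: 4 (4S)-4-benzyl-3-(bromoacetyl)-1,3-oxazolidin-2-one, via lithium oxazolidinide 3 (not isolated)
Conditions: n-BuLi, THF, −78 °C; then 2, −78 → 0 °C
Reagents that add atoms: none
Why: N-acylation of the lithium oxazolidinide by the acyl bromide is much faster than displacement of the alkyl bromide (Evans auxiliary acylation).

Step 2
Reactants: 4 (4S)-4-benzyl-3-(bromoacetyl)-1,3-oxazolidin-2-one; 5 4-fluoro-3-hydroxybenzonitrile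
Product: 6 (4S)-4-benzyl-3-[(5-cyano-2-fluorophenoxy)acetyl]-1,3-oxazolidin-2-one
Conditions: K2CO3, MeCN, 23 °C
Reagents that add atoms: none
Why: Williamson ether synthesis; the acidic phenol is deprotonated by K2CO3 and displaces the activated α-bromide by SN2 without touching the imide or the aryl fluoride.

Step 3
Reactants: 7 3,4-dihydroxybenzaldehyde
Product: 8 3,4-bis(allyloxy)benzaldehyde
Conditions: allyl bromide, K2CO3, DMF, 60 °C
Reagents that add atoms: allyl bromide C=CCBr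
Why: double Williamson O-allylation; allyl ethers are used because all can be removed together at the end without base, acid or hydrogen.

Step 4
Reactants: 6 (4S)-4-benzyl-3-[(5-cyano-2-fluorophenoxy)acetyl]-1,3-oxazolidin-2-one; 8 3,4-bis(allyloxy)benzaldehyde
Product: 11 (4S)-4-benzyl-3-[(2S,3R)-3-[3,4-bis(allyloxy)phenyl]-2-(5-cyano-2-fluorophenoxy)-3-hydroxypropanoyl]-1,3-oxazolidin-2-one, via (Z)-dibutylboron enolate 9 (not isolated), via dibutylboron aldolate 10 (not isolated)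
Conditions: Bu2BOTf, i-Pr2NEt, CH2Cl2, 0 °C; 8, −78 → 0 °C; then pH 7 buffer (NaH2PO4/Na2HPO4), MeOH, 30% H2O2, 0 °C
Reagents that add atoms: none
Why: Evans syn aldol; the (Z)-boron enolate reacts through a Zimmerman–Traxler chair on the face away from the benzyl group of the (S)-auxiliary, forming the C2–C3 bond and setting both new centres (2S,3R).

Step 5
Reactants: 11 the syn aldol imide
Product: 12 3-{[(1R,2R)-1-[3,4-bis(allyloxy)phenyl]-1,3-dihydroxypropan-2-yl]oxy}-4-fluorobenzonitrile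
Conditions: LiBH4, H2O (1 equiv), THF, 0 °C
Reagents that add atoms: none
Why: reductive cleavage of the N-acyloxazolidinone removes the acidic α-carbonyl hydrogen before any basic step; nitrile, aryl fluoride and allyl ethers are inert and no stereocentre is touched (the C2 descriptor changes only through CIP priorities).

Step 6
Reactants: 12 the (1R,2R)-diol
Product: 13 3-{[(1R,2R)-1-[3,4-bis(allyloxy)phenyl]-1-hydroxy-3-[(triisopropylsilyl)oxy]propan-2-yl]oxy}-4-fluorobenzonitrile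
Conditions: TIPSCl, imidazole, DMF, 0 → 23 °C
Reagents that add atoms: triisopropylsilyl chloride CC(C)[Si](Cl)(C(C)C)C(C)C
Why: selective silylation of the primary over the hindered benzylic hydroxyl; the bulky TIPS group resists O-to-O silyl migration under the alkoxide conditions of step 9.

Step 7
Reactants: 13 the syn (1R,2R) alcohol
Product: 14 (1S,2R)-1-[3,4-bis(allyloxy)phenyl]-2-(5-cyano-2-fluorophenoxy)-3-[(triisopropylsilyl)oxy]propyl 4-nitrobenzoate
Conditions: PPh3, DIAD, 4-nitrobenzoic acid, toluene, 0 → 23 °C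
Reagents that add atoms: 4-nitrobenzoic acid OC(=O)c1ccc(cc1)[N+](=O)[O-]
Why: Mitsunobu esterification; SN2 displacement of the alkoxyphosphonium by the carboxylate inverts the benzylic centre (1R to 1S), turning the syn aldol relationship into the anti one, and the two β-oxygen substituents disfavour ionisation.

Step 8
Reactants: 14 the inverted 4-nitrobenzoate
Product: 15 3-{[(1S,2R)-1-[3,4-bis(allyloxy)phenyl]-1-hydroxy-3-[(triisopropylsilyl)oxy]propan-2-yl]oxy}-4-fluorobenzonitrile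
Conditions: K2CO3 (0.2 equiv), MeOH/THF, 0 °C
Reagents that add atoms: none
Why: base-catalysed transesterification cleaves the activated ester at the acyl carbon, so the inverted carbinol configuration is kept.

Step 9
Reactants: 15 the anti (1S,2R) alcohol
Product: 16 (2S,3R)-2-[3,4-bis(allyloxy)phenyl]-3-{[(triisopropylsilyl)oxy]methyl}-2,3-dihydro-1,4-benzodioxine-6-carbonitrile (2,3-cis)
Conditions: KN(SiMe3)2, THF, −20 → 23 °C
Reagents that add atoms: none
Why: intramolecular SNAr (6-exo) of the benzylic alkoxide on the fluoride activated by the para nitrile closes the dioxane ring without breaking a bond to either stereocentre, so the anti alcohol gives only the cis ring.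

Step 10
Reactants: 16 the cis-benzodioxane nitrile
Product: 18 (2S,3R)-2-[3,4-bis(allyloxy)phenyl]-3-{[(triisopropylsilyl)oxy]methyl}-2,3-dihydro-1,4-benzodioxine-6-carbaldehyde, via N-aluminio aldimine 17 (not isolated)
Conditions: i-Bu2AlH, toluene, −78 °C; then 1 M aq. HCl, 0 °C
Reagents that add atoms: water O
Why: partial hydride reduction of the nitrile stops at the N-aluminated aldimine, which is hydrolysed to the aldehyde on work-up; silyl and allyl ethers are untouched.

Step 11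
Reactants: 18 the benzodioxane aldehyde; 19 malonic acid
Product: 21 (2E)-3-[(2S,3R)-2-[3,4-bis(allyloxy)phenyl]-3-{[(triisopropylsilyl)oxy]methyl}-2,3-dihydro-1,4-benzodioxin-6-yl]prop-2-enoic acid, via arylidenemalonic acid 20 (not isolated)
Conditions: pyridine, piperidine (cat.), 80 °C
Reagents that add atoms: none
Why: Knoevenagel–Doebner condensation (aldol-type condensation then decarboxylation) gives the (E)-cinnamic acid, and at this stage the molecule has no base-labile stereocentre.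

Step 12
Reactants: 22 4-bromo-2-methoxyphenol
Product: 23 1-(allyloxy)-4-bromo-2-methoxybenzene
Conditions: allyl bromide, K2CO3, acetone, reflux
Reagents that add atoms: allyl bromide C=CCBr
Why: Williamson O-allylation of the phenol.

Step 13
Reactants: 23 1-(allyloxy)-4-bromo-2-methoxybenzene; 24 methyl (2R)-oxirane-2-carboxylate
Product: 26 methyl (2R)-3-[4-(allyloxy)-3-methoxyphenyl]-2-hydroxypropanoate, via arylmagnesium bromide 25 (not isolated)
Conditions: Mg, THF, 40 °C; then CuI (10 mol %), 24, THF, −40 → −20 °C; aq. NH4Cl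
Reagents that add atoms: none
Why: copper-catalysed Grignard opening of the epoxide at its CH2 carbon (SN2) outruns addition to the ester at low temperature; the chiral-pool centre is not attacked and stays R.

Step 14
Reactants: 26 the methyl (R)-lactate
Product: 27 allyl (2R)-3-[4-(allyloxy)-3-methoxyphenyl]-2-hydroxypropanoate
Conditions: allyl alcohol (solvent), Ti(OiPr)4 (10 mol %), 80 °C
Reagents that add atoms: allyl alcohol C=CCO
Why: titanium-alkoxide-catalysed transesterification driven by excess allyl alcohol; the conditions are neutral, so the α-hydroxy centre does not racemise.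

Step 15
Reactants: 21 the benzodioxane cinnamic acid; 27 the allyl (R)-lactate
Product: 28 (2R)-1-(allyloxy)-3-[4-(allyloxy)-3-methoxyphenyl]-1-oxopropan-2-yl (2E)-3-[(2S,3R)-2-[3,4-bis(allyloxy)phenyl]-3-{[(triisopropylsilyl)oxy]methyl}-2,3-dihydro-1,4-benzodioxin-6-yl]prop-2-enoate
Conditions: DCC, DMAP (cat.), CH2Cl2, 0 → 23 °C
Reagents that add atoms: none
Why: Steglich esterification; carbodiimide activation and DMAP acyl transfer acylate the secondary hydroxyl with retention, since no bond to the stereocentre is broken.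

Step 16
Reactants: 28 the silyl-protected ester
Product: 29 (2R)-1-(allyloxy)-3-[4-(allyloxy)-3-methoxyphenyl]-1-oxopropan-2-yl (2E)-3-[(2S,3R)-2-[3,4-bis(allyloxy)phenyl]-3-(hydroxymethyl)-2,3-dihydro-1,4-benzodioxin-6-yl]prop-2-enoate
Conditions: HF·pyridine, pyridine, THF, 0 → 23 °C
Reagents that add atoms: none
Why: fluoride-mediated desilylation under buffered conditions leaves the esters, allyl groups and cis ring intact.

Step 17
Reactants: 29 the primary alcohol
Product: 31 (2S,3S)-3-[3,4-bis(allyloxy)phenyl]-7-[(1E)-3-{[(2R)-1-(allyloxy)-3-[4-(allyloxy)-3-methoxyphenyl]-1-oxopropan-2-yl]oxy}-3-oxoprop-1-en-1-yl]-2,3-dihydro-1,4-benzodioxine-2-carboxylic acid, via aldehyde 30 (not isolated)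
Conditions: TEMPO (cat.), PhI(OAc)2, MeCN/H2O (1:1), 0 → 23 °C
Reagents that add atoms: water O
Why: oxoammonium (TEMPO) oxidation takes the primary alcohol through the aldehyde hydrate to the acid in a slightly acidic medium, so the α-aryloxy aldehyde is consumed before it can epimerise; alkenes and allyl ethers are tolerated.

Step 18
Reactants: 31 the tetra-allyl acid
Product: 32 (2S,3S)-7-[(1E)-3-{[(1R)-1-carboxy-2-(4-hydroxy-3-methoxyphenyl)ethyl]oxy}-3-oxoprop-1-en-1-yl]-3-(3,4-dihydroxyphenyl)-2,3-dihydro-1,4-benzodioxine-2-carboxylic acid (target)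
Conditions: Pd(PPh3)4 (10 mol %), morpholine, THF (degassed), 23 °C; then dilute aq. HCl
Reagents that add atoms: none
Why: Tsuji–Trost deallylation; zerovalent palladium ionises the allyl ester and the three allyl aryl ethers to π-allyl complexes that morpholine traps, while the ring acid is a carboxylate (cannot epimerise) and the cinnamate ester is untouched.

**Compound list**
1 | (4S)-4-benzyl-1,3-oxazolidin-2-one | O=C1OC[C@H](Cc2ccccc2)N1 | starting material
2 | bromoacetyl bromide | O=C(Br)CBr | starting material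
3 | lithium (4S)-4-benzyl-2-oxo-1,3-oxazolidin-3-ide | O=C1OC[C@H](Cc2ccccc2)N1[Li] | intermediate
4 | (4S)-4-benzyl-3-(bromoacetyl)-1,3-oxazolidin-2-one | O=C1OC[C@H](Cc2ccccc2)N1C(=O)CBr | intermediate
5 | 4-fluoro-3-hydroxybenzonitrile | N#Cc1ccc(F)c(O)c1 | starting material
6 | (4S)-4-benzyl-3-[(5-cyano-2-fluorophenoxy)acetyl]-1,3-oxazolidin-2-one | O=C1OC[C@H](Cc2ccccc2)N1C(=O)COc1cc(C#N)ccc1F | intermediate
7 | 3,4-dihydroxybenzaldehyde | O=Cc1ccc(O)c(O)c1 | starting material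
8 | 3,4-bis(allyloxy)benzaldehyde | O=Cc1ccc(OCC=C)c(OCC=C)c1 | intermediate
9 | (Z)-dibutylboron enolate of 6 | O=C1OC[C@H](Cc2ccccc2)N1/C(OB(CCCC)CCCC)=C/Oc1cc(C#N)ccc1F | intermediate
10 | dibutylboron aldolate of 11 | O=C1OC[C@H](Cc2ccccc2)N1C(=O)[C@@H](Oc1cc(C#N)ccc1F)[C@H](OB(CCCC)CCCC)c1ccc(OCC=C)c(OCC=C)c1 | intermediate
11 | (4S)-4-benzyl-3-[(2S,3R)-3-[3,4-bis(allyloxy)phenyl]-2-(5-cyano-2-fluorophenoxy)-3-hydroxypropanoyl]-1,3-oxazolidin-2-one | O=C1OC[C@H](Cc2ccccc2)N1C(=O)[C@@H](Oc1cc(C#N)ccc1F)[C@H](O)c1ccc(OCC=C)c(OCC=C)c1 | intermediate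
12 | 3-{[(1R,2R)-1-[3,4-bis(allyloxy)phenyl]-1,3-dihydroxypropan-2-yl]oxy}-4-fluorobenzonitrile | OC[C@@H](Oc1cc(C#N)ccc1F)[C@H](O)c1ccc(OCC=C)c(OCC=C)c1 | intermediate
13 | 3-{[(1R,2R)-1-[3,4-bis(allyloxy)phenyl]-1-hydroxy-3-[(triisopropylsilyl)oxy]propan-2-yl]oxy}-4-fluorobenzonitrile | CC(C)[Si](C(C)C)(C(C)C)OC[C@@H](Oc1cc(C#N)ccc1F)[C@H](O)c1ccc(OCC=C)c(OCC=C)c1 | intermediate
14 | (1S,2R)-1-[3,4-bis(allyloxy)phenyl]-2-(5-cyano-2-fluorophenoxy)-3-[(triisopropylsilyl)oxy]propyl 4-nitrobenzoate | CC(C)[Si](C(C)C)(C(C)C)OC[C@@H](Oc1cc(C#N)ccc1F)[C@@H](OC(=O)c1ccc(cc1)[N+](=O)[O-])c1ccc(OCC=C)c(OCC=C)c1 | intermediate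
15 | 3-{[(1S,2R)-1-[3,4-bis(allyloxy)phenyl]-1-hydroxy-3-[(triisopropylsilyl)oxy]propan-2-yl]oxy}-4-fluorobenzonitrile | CC(C)[Si](C(C)C)(C(C)C)OC[C@@H](Oc1cc(C#N)ccc1F)[C@@H](O)c1ccc(OCC=C)c(OCC=C)c1 | intermediate
16 | (2S,3R)-2-[3,4-bis(allyloxy)phenyl]-3-{[(triisopropylsilyl)oxy]methyl}-2,3-dihydro-1,4-benzodioxine-6-carbonitrile (cis) | CC(C)[Si](C(C)C)(C(C)C)OC[C@H]1Oc2cc(C#N)ccc2O[C@H]1c1ccc(OCC=C)c(OCC=C)c1 | intermediate
17 | N-(diisobutylaluminio) aldimine of 18 | CC(C)C[Al](CC(C)C)N=Cc1ccc2c(c1)O[C@H](CO[Si](C(C)C)(C(C)C)C(C)C)[C@H](c1ccc(OCC=C)c(OCC=C)c1)O2 | intermediate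
18 | (2S,3R)-2-[3,4-bis(allyloxy)phenyl]-3-{[(triisopropylsilyl)oxy]methyl}-2,3-dihydro-1,4-benzodioxine-6-carbaldehyde | O=Cc1ccc2c(c1)O[C@H](CO[Si](C(C)C)(C(C)C)C(C)C)[C@H](c1ccc(OCC=C)c(OCC=C)c1)O2 | intermediate
19 | malonic acid | OC(=O)CC(=O)O | starting material
20 | 2-{[(2S,3R)-2-[3,4-bis(allyloxy)phenyl]-3-{[(triisopropylsilyl)oxy]methyl}-2,3-dihydro-1,4-benzodioxin-6-yl]methylidene}propanedioic acid | OC(=O)C(C(=O)O)=Cc1ccc2c(c1)O[C@H](CO[Si](C(C)C)(C(C)C)C(C)C)[C@H](c1ccc(OCC=C)c(OCC=C)c1)O2 | intermediate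
21 | (2E)-3-[(2S,3R)-2-[3,4-bis(allyloxy)phenyl]-3-{[(triisopropylsilyl)oxy]methyl}-2,3-dihydro-1,4-benzodioxin-6-yl]prop-2-enoic acid | OC(=O)/C=C/c1ccc2c(c1)O[C@H](CO[Si](C(C)C)(C(C)C)C(C)C)[C@H](c1ccc(OCC=C)c(OCC=C)c1)O2 | intermediate
22 | 4-bromo-2-methoxyphenol | COc1cc(Br)ccc1O | starting material
23 | 1-(allyloxy)-4-bromo-2-methoxybenzene | COc1cc(Br)ccc1OCC=C | intermediate
24 | methyl (2R)-oxirane-2-carboxylate | COC(=O)[C@H]1CO1 | starting material
25 | [4-(allyloxy)-3-methoxyphenyl]magnesium bromide | COc1cc([Mg]Br)ccc1OCC=C | intermediate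
26 | methyl (2R)-3-[4-(allyloxy)-3-methoxyphenyl]-2-hydroxypropanoate | COC(=O)[C@H](O)Cc1ccc(OCC=C)c(OC)c1 | intermediate
27 | allyl (2R)-3-[4-(allyloxy)-3-methoxyphenyl]-2-hydroxypropanoate | C=CCOC(=O)[C@H](O)Cc1ccc(OCC=C)c(OC)c1 | intermediate
28 | (2R)-1-(allyloxy)-3-[4-(allyloxy)-3-methoxyphenyl]-1-oxopropan-2-yl (2E)-3-[(2S,3R)-2-[3,4-bis(allyloxy)phenyl]-3-{[(triisopropylsilyl)oxy]methyl}-2,3-dihydro-1,4-benzodioxin-6-yl]prop-2-enoate | C=CCOC(=O)[C@@H](Cc1ccc(OCC=C)c(OC)c1)OC(=O)/C=C/c1ccc2c(c1)O[C@H](CO[Si](C(C)C)(C(C)C)C(C)C)[C@H](c1ccc(OCC=C)c(OCC=C)c1)O2 | intermediate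
29 | (2R)-1-(allyloxy)-3-[4-(allyloxy)-3-methoxyphenyl]-1-oxopropan-2-yl (2E)-3-[(2S,3R)-2-[3,4-bis(allyloxy)phenyl]-3-(hydroxymethyl)-2,3-dihydro-1,4-benzodioxin-6-yl]prop-2-enoate | C=CCOC(=O)[C@@H](Cc1ccc(OCC=C)c(OC)c1)OC(=O)/C=C/c1ccc2c(c1)O[C@H](CO)[C@H](c1ccc(OCC=C)c(OCC=C)c1)O2 | intermediate
30 | (2R)-1-(allyloxy)-3-[4-(allyloxy)-3-methoxyphenyl]-1-oxopropan-2-yl (2E)-3-[(2S,3S)-2-[3,4-bis(allyloxy)phenyl]-3-formyl-2,3-dihydro-1,4-benzodioxin-6-yl]prop-2-enoate | C=CCOC(=O)[C@@H](Cc1ccc(OCC=C)c(OC)c1)OC(=O)/C=C/c1ccc2c(c1)O[C@H](C=O)[C@H](c1ccc(OCC=C)c(OCC=C)c1)O2 | intermediate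
31 | (2S,3S)-3-[3,4-bis(allyloxy)phenyl]-7-[(1E)-3-{[(2R)-1-(allyloxy)-3-[4-(allyloxy)-3-methoxyphenyl]-1-oxopropan-2-yl]oxy}-3-oxoprop-1-en-1-yl]-2,3-dihydro-1,4-benzodioxine-2-carboxylic acid | C=CCOC(=O)[C@@H](Cc1ccc(OCC=C)c(OC)c1)OC(=O)/C=C/c1ccc2c(c1)O[C@H](C(=O)O)[C@H](c1ccc(OCC=C)c(OCC=C)c1)O2 | intermediate
32 | (2S,3S)-7-[(1E)-3-{[(1R)-1-carboxy-2-(4-hydroxy-3-methoxyphenyl)ethyl]oxy}-3-oxoprop-1-en-1-yl]-3-(3,4-dihydroxyphenyl)-2,3-dihydro-1,4-benzodioxine-2-carboxylic acid | COc1cc(C[C@@H](OC(=O)/C=C/c2ccc3c(c2)O[C@H](C(=O)O)[C@H](c2ccc(O)c(O)c2)O3)C(=O)O)ccc1O | target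

**Totals**
Total steps: 18. Longest linear sequence: 14 steps (steps 1, 2, 4 to 11, 15 to 18).

**Three steps most likely to fail, with fallbacks**

Step 7 (Mitsunobu inversion). The alcohol is hindered and its aryl group is electron-rich, so partial ionisation (retention, leading later to the trans ring) or poor conversion is possible. The fallback sets out from 13 and comes back at 15. Buffered Dess–Martin oxidation (NaHCO3, CH2Cl2, 0 °C) gives the aryl ketone 3-{[(2R)-1-[3,4-bis(allyloxy)phenyl]-1-oxo-3-[(triisopropylsilyl)oxy]propan-2-yl]oxy}-4-fluorobenzonitrile F1. Reagent-controlled Corey–Bakshi–Shibata reduction of F1 ((S)-2-methyl-CBS-oxazaborolidine, catecholborane, toluene, −40 °C, aryl as the large group) then delivers the (1S) alcohol 15 without any substitution at the benzylic carbon.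

Step 13 (Grignard opening of the glycidate). The aryl Grignard may add to the ester of 24. The fallback sets out from 23 and comes back at 27, using an epoxide that carries no ester and installing the acid afterwards. The Grignard 25 made from 23 is added with CuI catalysis at −30 °C to (S)-glycidol, pre-converted to its magnesium alkoxide with i-PrMgCl, to give (2R)-3-[4-(allyloxy)-3-methoxyphenyl]propane-1,2-diol F2. Selective oxidation of the primary hydroxyl (TEMPO cat., NaClO2, NaOCl cat., MeCN/pH 6.7 buffer of NaH2PO4/Na2HPO4) gives (2R)-3-[4-(allyloxy)-3-methoxyphenyl]-2-hydroxypropanoic acid F3. Carboxylate alkylation (allyl bromide, KHCO3, DMF) then gives 27.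

Step 15 (Steglich coupling). A conjugated acid and a hindered, deactivated α-hydroxy ester can give N-acylurea and slow acyl transfer. The fallback sets out from 27 and 18 and comes back at 28, forming the cinnamate by C–C rather than C–O bond formation. Heating 27 with Meldrum's acid (toluene, 100 °C) gives the malonic half-ester 3-{[(2R)-1-(allyloxy)-3-[4-(allyloxy)-3-methoxyphenyl]-1-oxopropan-2-yl]oxy}-3-oxopropanoic acid F4. Knoevenagel–Doebner condensation of F4 with aldehyde 18 (pyridine, piperidine cat., 60 °C) passes through the arylidenemalonate half-ester of 18 and F4, F5, and decarboxylates to 28; steps 11 and 15 are then not needed.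

Further compounds
F1 | step 7 | 3-{[(2R)-1-[3,4-bis(allyloxy)phenyl]-1-oxo-3-[(triisopropylsilyl)oxy]propan-2-yl]oxy}-4-fluorobenzonitrile | CC(C)[Si](C(C)C)(C(C)C)OC[C@@H](Oc1cc(C#N)ccc1F)C(=O)c1ccc(OCC=C)c(OCC=C)c1
F2 | step 13 | (2R)-3-[4-(allyloxy)-3-methoxyphenyl]propane-1,2-diol | OC[C@H](O)Cc1ccc(OCC=C)c(OC)c1
F3 | step 13 | (2R)-3-[4-(allyloxy)-3-methoxyphenyl]-2-hydroxypropanoic acid | OC(=O)[C@H](O)Cc1ccc(OCC=C)c(OC)c1
F4 | step 15 | 3-{[(2R)-1-(allyloxy)-3-[4-(allyloxy)-3-methoxyphenyl]-1-oxopropan-2-yl]oxy}-3-oxopropanoic acid | C=CCOC(=O)[C@@H](Cc1ccc(OCC=C)c(OC)c1)OC(=O)CC(=O)O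
F5 | step 15 | 2-{[(2S,3R)-2-[3,4-bis(allyloxy)phenyl]-3-{[(triisopropylsilyl)oxy]methyl}-2,3-dihydro-1,4-benzodioxin-6-yl]methylidene}-3-{[(2R)-1-(allyloxy)-3-[4-(allyloxy)-3-methoxyphenyl]-1-oxopropan-2-yl]oxy}-3-oxopropanoic acid | C=CCOC(=O)[C@@H](Cc1ccc(OCC=C)c(OC)c1)OC(=O)C(C(=O)O)=Cc1ccc2c(c1)O[C@H](CO[Si](C(C)C)(C(C)C)C(C)C)[C@H](c1ccc(OCC=C)c(OCC=C)c1)O2
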